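## Structural features

The target is a C40 carotenoid. An all-E heptaene chain (C9 to C9', methyls on C9, C13, C13', C9') links two 4,4,7a-trimethyl-2,4,5,6,7,7a-hexahydrobenzofuran bicycles through C8 and C8'. Each bicycle is a cyclohexane fused to a 2,5-dihydrofuran: O bridges C5 and C8, and C6=C7 is the ring alkene. Carotenoid numbering is used throughout, with primes for end A.

End B carries C3 (secondary carbinol), C5 (quaternary O–C) and C8 (O–CH), configured (3R,5S,8S). The 3-hydroxyl is trans to the ring oxygen, and the chain at C8 is trans to the C5 methyl. End A is (5'R,8'S), with the chain cis to the C5' methyl. The two quaternary centres therefore have opposite sense while C8 and C8' have the same sense. The end B ring also belongs to the mirror-image series of the usual (4R)-hydroxy-trimethylcyclohexanone building block.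

The C8–O bonds are doubly allylic and ionize readily with acid, which scrambles C8. The polyene is sensitive to light, oxygen and acid, and H-8 is γ to any carbonyl placed at C11.

The real difficulty is C8/C8'. Each lies 1,3 to a quaternary centre across the ring oxygen, in a nearly flat ring that gives almost no facial bias. The two ends need opposite relative configurations, and C9=C10 must be E.

The key step uses the fact that C8 is allylic to C9=C10. The O–C8 bond and the E C9=C10 bond can form together from a C8=C9 alkene and a reagent-set C10 carbinol, while the Z C6=C7 bond (taken from a butenolide) holds the C5 hydroxyl next to C8.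

## Logic of the disconnections

43 ⇒ 42: only the O–Si bond at C3 is cut. The hydroxyl stays masked through all carbanion and hydride steps. The forward step must be a fluoride cleavage without acid, because both C8–O bonds are doubly allylic.

42 ⇒ 41 + 36: the C11'=C12' bond is cut. Both bicycles then enter as aldehydes, so no carbanion is ever generated directly beside a C8–O bond. C40 falls to C25 + C15. The forward olefination must be E-selective and must add to 36 faster than it removes H-8'.

41 ⇒ 21 + 40: the C11=C12 bond is cut in the same way, so one symmetric C10 linchpin (40) serves both couplings. The demand is mono-olefination of a bifunctional reagent.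

40 ⇒ 39 ⇒ 38 ⇒ 37: the two C–P bonds, then the C–Br bonds, then the oxidation level are removed. This leads back to a purchasable C10 unit that already holds the central triene. The forward steps must keep the three E double bonds.

21 ⇒ 20 ⇒ 19: the oxidation level and the ester at C11 are adjusted. Nothing is simplified in the skeleton. The demand is reagents that are neither acidic nor basic enough to touch C8.

19 ⇒ 18: the O–C8 bond is cut (key step). The ring, the C8 centre and the E C9=C10 bond are all traced back to one secondary carbinol at C10 and a Z,E diene. The forward step must be a clean syn-SN2' displacement without ionization at C10, C5 or C8.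

18 ⇒ 17: the C10–H bond is cut. The carbinol comes from a ketone by reagent control, so its configuration is independent of the ring centres. The same reagent then serves the trans end B and the cis end A.

17 ⇒ 16 + 5: the C8=C9 bond is cut. A stabilized ylide gives the E trisubstituted alkene, and the lactol delivers the Z C6=C7 bond with the C5 hydroxyl already free. The forward step must olefinate without conjugate addition of that hydroxyl to the new dienone.

5 ⇒ 4 ⇒ 3 ⇒ 2 ⇒ 1: the C=P, C–Br and ester C–O bonds are removed in turn. The C9–C11 unit with the C19 methyl comes from a four-carbon hydroxy ketone. The demand is bromination on the ethyl side only.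

16 ⇒ 15 ⇒ 14 ⇒ 12 + 13: the lactol is taken back to the lactone, then C6=C7 and the ester C–O bond are cut. Tethering the phosphonate to the C5 oxygen makes the hindered C6 ketone reachable and fixes the Z geometry. The demand is acylation of a tertiary α-ketol.

12 ⇒ 11 ⇒ 10 ⇒ 9 ⇒ 8 ⇒ 7 ⇒ 6: the C5–O bond is cut (enol ether oxidation), then the C3 carbinol is traced to a ketone. The ring with all its carbons is purchasable. The forward steps must pick the correct catalyst enantiomer for C3 and oxidize C5 on the face opposite to the C3 silyloxy group.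

36 ⇒ 35 ⇒ 34 ⇒ 33 ⇒ 32 ⇒ 31 + 5 ⇒ 30 ⇒ 29 ⇒ 28 + 13: end A repeats the same cuts. The cis relation is met by the same C10' carbinol configuration combined with the opposite C5' configuration.

28 ⇒ 27 ⇒ 26 ⇒ 25 ⇒ 24 ⇒ 23 ⇒ 22: the C6' carbonyl comes from an exocyclic alkene, and the tertiary carbinol from the epoxide of an allylic alcohol. The quaternary centre is thus set by a reagent-controlled epoxidation of an achiral, purchasable ring. The demand is a transposition that never breaks the C5'–O bond.

## Other disconnections considered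

Alternative 1: The cut removes both the C1'–C6' ring bond and the O–C5' bond of end A, back to the acyclic allenyl carbinol A1. In the forward step HNTf2 in hexafluoroisopropanol protonates the trisubstituted alkene, the C1' cation is trapped by the central allene carbon C6', and the C8' hydroxyl captures the C5' cation to give A2.
- In its favour: two rings, one C–C bond and the quaternary centre form in one operation from a linear precursor. Chirality flows from an easily set secondary carbinol to C5', so no enantiopure α-ketol is needed. On this point it is better than the chosen plan, which spends steps 17–21 on 28.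
- Against it here: A2 ends at C9' as a CH2O group on C8'. The C19' methyl, the E C9'=C10' bond and C10'–C11' would still have to be built through a carbonyl placed directly on the C8' stereocentre (epimerizable) and an olefination of a methyl ketone (weakly E-selective).
- The relay from C8' to C5' passes through a planar cation that must choose a face on the basis of H against CH2OPiv, and the target needs the cis relation. The superacid is a hazard for an allylic ether, and proton loss or other cyclization modes can compete.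
- It serves end A only.
- Comparison: on structure the chosen plan delivers the whole C15 unit with C9=C10 in place. On mechanism the chosen step is a metal-mediated stereospecific displacement against a stepwise cation cascade. On step economy the alternative is better up to the bicycle and worse from there to the C15 aldehyde, so the totals would be about equal.

Alternative 2: The cut removes O–C8 and C6=C7 of end B, back to the α-ketol 12 and the vinylphosphonium salt A3. In the forward step NaH forms the C5 alkoxide, which adds to the β-carbon of A3, and the ylide at C7 condenses with the C6 ketone to give A4.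
- In its favour: it starts from 12, the same α-ketol as the chosen route, and reaches the bicycle in one step where the chosen route needs six (steps 9–14). This is clearly better step economy to the ring. The Z ring alkene is automatic and no transition metal is needed. C8 in A4 is only singly allylic, so at that stage it is the equal or better of 19 in acid stability.
- Against it here: C8 is created under the sole influence of the remote C5 centre, which is exactly the weak bias. A non-stabilized ylide must attack a ketone flanked by two fully substituted carbons.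
- Downstream, the ketal must be opened with acid and the C9 carbonyl then sits on C8. That could allow equilibration toward the trans isomer (a possible gain for end B, a loss for end A, which needs cis). The olefination of the methyl ketone leaves C9=C10 to a poor E/Z preference.
- Comparison: on structure both routes reach the C15 alcohol 20. On mechanism the chosen plan sets C8 and the alkene geometry by one reagent-controlled carbinol, while the alternative leaves both to substrate control. On step economy the alternative is better by about three steps.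

Alternative 3: The cut removes O–C8' of end A at the C15 stage, back to the hydroxy vinylallene A5. In the forward step cationic monovalent gold (Ph3PAuCl with AgBF4) activates the allene and the C5' hydroxyl adds to C8' in a 5-endo closure to give A6.
- In its favour: cycloisomerization of α-hydroxy allenes is a well-established, mild reaction that tolerates tertiary alcohols and transfers the axis to the new centre. The E C9'=C10' bond is already present in A5 and is not made in the key step, so on alkene geometry it is better than the chosen plan. There is no leaving group and hence no ionization pathway. From 28 it would need about five steps to 36 against eight, so it is also better in step economy.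
- Against it here: the stereochemical information must first be stored in an allene axis. That axis would be set relative to C5' by a diastereoselective alkynylation of the hindered ketone 28 and a stereospecific SN2' reduction of the propargylic carbinol. These are two substrate-controlled relays whose sense is dictated by the ring, while the target needs cis at one end and trans at the other.
- Gold can also epimerize allene axes, and vinylallenes can undergo competing carbocyclization.
- Comparison: the fidelity of axis-to-centre transfer should equal that of the carbinol-to-centre transfer chosen here. The chosen plan is better in how the information is installed: a catalyst-set sp3 carbinol that is independent of the ring, with the same catalyst serving both ends.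

Key step: step 14

Remarks on the chemistry:
- The C10 descriptor of 18 was checked against a syn-SN2' course (10S gives 8S with E C9=C10) and against 43; no structure needed correction.
- The design of 18 is tightened in three ways: the carbinol is generated last (step 13) from a salt-free Wittig product, the acyl group is kept on O11 to suppress ionization at C10, and 18 is used without storage.
- The C10 dialdehyde 37 and β-cyclocitral 22 are taken as purchasable.
- From step 12 on, all operations are run under argon in dim light.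

## Steps

Step 1
Reactants: 1 1-hydroxybutan-2-one
Product: 2 2-oxobutyl pivalate
Conditions: PivCl, pyridine, 4-(dimethylamino)pyridine (cat.), CH2Cl2, 0 °C → rt
Reagents that add atoms: pivaloyl chloride, CC(C)(C)C(Cl)=O
Why: Acylation of a primary alcohol. The bulky pivalate resists acyl migration and attack by the later ylide carbon, and is carried to step 15.

Step 2
Reactants: 2 2-oxobutyl pivalate
Product: 3 (±)-3-bromo-2-oxobutyl pivalate
Conditions: Br2, HBr (cat.), CH2Cl2, 0 °C → rt
Reagents that add atoms: bromine, BrBr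
Why: Acid-catalysed α-bromination of a ketone. The acyloxy group retards enolization toward C1 as a halogen would, so the enol forms on the ethyl side and bromine enters at C3.

Step 3
Reactants: 3 (±)-3-bromo-2-oxobutyl pivalate
Product: 5 2-oxo-3-(triphenyl-λ5-phosphanylidene)butyl pivalate, via phosphonium bromide 4 (not isolated)
Conditions: PPh3, toluene, 60 °C; then Na2CO3, H2O/CH2Cl2, rt
Reagents that add atoms: triphenylphosphine, c1ccc(cc1)P(c1ccccc1)c1ccccc1
Why: SN2 quaternization of the α-bromo ketone and deprotonation of the acidic α-CH give the acyl-stabilized phosphorane, which can be stored and used salt-free.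

Step 4
Reactants: 6 ketoisophorone
Product: 7 (R)-4-hydroxy-2,6,6-trimethylcyclohex-2-en-1-one
Conditions: RuCl[(R,R)-TsNCHPhCHPhNH2](p-cymene) (1 mol%), i-PrOH, rt
Reagents that add atoms: none
Why: Noyori asymmetric transfer hydrogenation; only the unhindered C4 carbonyl reacts. The ring alkene takes the place of the aryl group of an aryl ketone, so the (R,R)-ligand should give the (R)-carbinol, which becomes C3 of end B.

Step 5
Reactants: 7 (R)-4-hydroxy-2,6,6-trimethylcyclohex-2-en-1-one
Product: 8 (R)-4-[(tert-butyldimethylsilyl)oxy]-2,6,6-trimethylcyclohex-2-en-1-one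
Conditions: TBSCl, imidazole, DMF, rt
Reagents that add atoms: tert-butyldimethylsilyl chloride, CC(C)(C)[Si](C)(C)Cl
Why: Standard silylation of a secondary alcohol; the silyl ether should survive every step up to the final fluoride treatment.

Step 6
Reactants: 8 (R)-4-[(tert-butyldimethylsilyl)oxy]-2,6,6-trimethylcyclohex-2-en-1-one
Product: 9 (4S)-4-[(tert-butyldimethylsilyl)oxy]-2,2,6-trimethylcyclohexan-1-one (both C6 epimers)
Conditions: H2 (1 atm), Pd/C, EtOAc, rt
Reagents that add atoms: none
Why: Hydrogenation of the conjugated trisubstituted alkene. The C6 centre forms as a mixture, which does not matter because it is made planar in step 7; the descriptor at the silyloxy carbon changes to S only through the priority rules.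

Step 7
Reactants: 9 (4S)-4-[(tert-butyldimethylsilyl)oxy]-2,2,6-trimethylcyclohexan-1-one
Product: 10 tert-butyldimethyl{[(1S)-3,5,5-trimethyl-4-(trimethylsilyloxy)cyclohex-3-en-1-yl]oxy}silane
Conditions: Me3SiOTf, Et3N, CH2Cl2, 0 °C
Reagents that add atoms: trimethylsilyl trifluoromethanesulfonate, C[Si](C)(C)OS(=O)(=O)C(F)(F)F
Why: Soft enolization. The other α-carbon is quaternary, so only the tetrasubstituted enol ether toward the methyl-bearing carbon can form.

Step 8
Reactants: 10 tert-butyldimethyl{[(1S)-3,5,5-trimethyl-4-(trimethylsilyloxy)cyclohex-3-en-1-yl]oxy}silane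
Product: 12 (2S,4R)-4-[(tert-butyldimethylsilyl)oxy]-2-hydroxy-2,6,6-trimethylcyclohexan-1-one, via α-silyloxy ketone 11 (not isolated)
Conditions: 3-chloroperbenzoic acid, hexane, −15 °C → rt; then K2CO3 (cat.), MeOH, 0 °C
Reagents that add atoms: 3-chloroperbenzoic acid, OOC(=O)c1cccc(Cl)c1
Why: Rubottom oxidation: epoxidation of the enol ether, opening with 1,4-silyl shift to 11, then methanolysis of the tertiary trimethylsilyl ether. The peracid should bond to the methyl-bearing carbon along the axial direction of the half-chair that has the silyloxy group equatorial, on the face opposite to that group (the sense of the predominant anti epoxidation of 3-acyloxy β-end groups). This places the new C5 hydroxyl trans to the C3 silyloxy group.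

Step 9
Reactants: 12 (2S,4R)-4-[(tert-butyldimethylsilyl)oxy]-2-hydroxy-2,6,6-trimethylcyclohexan-1-one; 13 diethylphosphonoacetic acid
Product: 14 (1S,5R)-5-[(tert-butyldimethylsilyl)oxy]-1,3,3-trimethyl-2-oxocyclohexyl (diethoxyphosphoryl)acetate
Conditions: N,N'-dicyclohexylcarbodiimide, 4-(dimethylamino)pyridine (cat.), CH2Cl2, 0 °C → rt
Reagents that add atoms: none
Why: Steglich esterification; the carbodiimide-activated phosphonoacetic acid is reactive enough to acylate a tertiary α-ketol.

Step 10
Reactants: 14 (1S,5R)-5-[(tert-butyldimethylsilyl)oxy]-1,3,3-trimethyl-2-oxocyclohexyl (diethoxyphosphoryl)acetate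
Product: 15 (6R,7aS)-6-[(tert-butyldimethylsilyl)oxy]-4,4,7a-trimethyl-5,6,7,7a-tetrahydro-1-benzofuran-2(4H)-one
Conditions: NaH, THF, 0 °C → rt
Reagents that add atoms: none
Why: Intramolecular Horner–Wadsworth–Emmons reaction. The tether makes the ketone between two fully substituted carbons reachable, and the five-membered ring forces the Z geometry of C6=C7.

Step 11
Reactants: 15 (6R,7aS)-6-[(tert-butyldimethylsilyl)oxy]-4,4,7a-trimethyl-5,6,7,7a-tetrahydro-1-benzofuran-2(4H)-one
Product: 16 (6R,7aS)-6-[(tert-butyldimethylsilyl)oxy]-4,4,7a-trimethyl-2,4,5,6,7,7a-hexahydro-1-benzofuran-2-ol (both anomers)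
Conditions: i-Bu2AlH (1.1 equiv), CH2Cl2, −78 °C
Reagents that add atoms: none
Why: Partial reduction of a lactone to the lactol through an aluminium hemiacetal that is stable at low temperature. C7a is quaternary, so the lactol cannot aromatize to a furan.

Step 12
Reactants: 16 (6R,7aS)-6-[(tert-butyldimethylsilyl)oxy]-4,4,7a-trimethyl-2,4,5,6,7,7a-hexahydro-1-benzofuran-2-ol; 5 2-oxo-3-(triphenyl-λ5-phosphanylidene)butyl pivalate
Product: 17 (3E,5Z)-5-[(2S,4R)-4-[(tert-butyldimethylsilyl)oxy]-2-hydroxy-2,6,6-trimethylcyclohexylidene]-3-methyl-2-oxopent-3-en-1-yl pivalate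
Conditions: toluene, 80 °C
Reagents that add atoms: none
Why: Wittig olefination of the ring-opened (Z)-hydroxy enal with an acyl-stabilized ylide gives the E trisubstituted C8=C9 bond. Salt-free neutral conditions and immediate use in step 13 are meant to keep the tertiary hydroxyl from adding to the dienone.

Step 13
Reactants: 17 (3E,5Z)-5-[(2S,4R)-4-[(tert-butyldimethylsilyl)oxy]-2-hydroxy-2,6,6-trimethylcyclohexylidene]-3-methyl-2-oxopent-3-en-1-yl pivalate
Product: 18 (2S,3E,5Z)-5-[(2S,4R)-4-[(tert-butyldimethylsilyl)oxy]-2-hydroxy-2,6,6-trimethylcyclohexylidene]-2-hydroxy-3-methylpent-3-en-1-yl pivalate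
Conditions: (S)-1-methyl-3,3-diphenyltetrahydro-1H,3H-pyrrolo[1,2-c][1,3,2]oxazaborole ((S)-Me-CBS, 0.2 equiv), BH3·SMe2, THF, −30 °C
Reagents that add atoms: none
Why: Corey–Bakshi–Shibata reduction. With the α-methyl dienyl group as the large and CH2OPiv as the small substituent, the (S)-catalyst should give the (10S)-carbinol (S because CH2O outranks the alkenyl carbon), independent of the remote ring centres.

Step 14
Reactants: 18 (2S,3E,5Z)-5-[(2S,4R)-4-[(tert-butyldimethylsilyl)oxy]-2-hydroxy-2,6,6-trimethylcyclohexylidene]-2-hydroxy-3-methylpent-3-en-1-yl pivalate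
Product: 19 (2E)-3-[(2S,6R,7aS)-6-[(tert-butyldimethylsilyl)oxy]-4,4,7a-trimethyl-2,4,5,6,7,7a-hexahydro-1-benzofuran-2-yl]but-2-en-1-yl pivalate
Conditions: PdCl2(MeCN)2 (5 mol%), THF, 0 °C; quench with Et3N
Reagents that add atoms: none
Why: Divalent palladium binds the C8=C9 π bond on the face that carries the C10 hydroxyl; the C5 oxygen, held beside C8 by the Z C6=C7 bond, bonds to C8 on that same face, and the C9–Pd bond then leaves together with the C10 hydroxyl, a net syn-SN2' displacement that gives water and returns the catalyst. The closest known reaction type is the palladium dichloride-catalysed dehydrative cyclization of monoallylic diols with 1,3-chirality transfer. The dihydrofuran closes in the 5-exo-trig mode, C9 staying outside the ring. The one new stereocentre, C8, is controlled by the C10 carbinol: in the reactive conformer H-10 eclipses C8=C9, and the (10S)-hydroxyl then lies on the face from which oxygen must add to give (8S), the chain trans to the C5 methyl. The same conformer turns C11 away from C8, so C9=C10 forms E. The step needs facial selectivity at C8 and E geometry, and both are secured by the carbinol because the bicycle barely differentiates the two faces. The reverse closure (C10 oxygen onto C7) is excluded because an E C8=C9 bond cannot sit in a five-membered ring, and the electron-withdrawing pivaloyloxy group on C11 disfavours ionization at C10.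

Step 15
Reactants: 19 (2E)-3-[(2S,6R,7aS)-6-[(tert-butyldimethylsilyl)oxy]-4,4,7a-trimethyl-2,4,5,6,7,7a-hexahydro-1-benzofuran-2-yl]but-2-en-1-yl pivalate
Product: 20 (2E)-3-[(2S,6R,7aS)-6-[(tert-butyldimethylsilyl)oxy]-4,4,7a-trimethyl-2,4,5,6,7,7a-hexahydro-1-benzofuran-2-yl]but-2-en-1-ol
Conditions: i-Bu2AlH (2.5 equiv), CH2Cl2, −78 °C
Reagents that add atoms: none
Why: Reductive cleavage of the pivalate under conditions that are neither acidic nor strongly basic, so the doubly allylic C8–O bond and the silyl ether stay intact.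

Step 16
Reactants: 20 (2E)-3-[(2S,6R,7aS)-6-[(tert-butyldimethylsilyl)oxy]-4,4,7a-trimethyl-2,4,5,6,7,7a-hexahydro-1-benzofuran-2-yl]but-2-en-1-ol
Product: 21 (2E)-3-[(2S,6R,7aS)-6-[(tert-butyldimethylsilyl)oxy]-4,4,7a-trimethyl-2,4,5,6,7,7a-hexahydro-1-benzofuran-2-yl]but-2-enal
Conditions: MnO2, CH2Cl2, rt
Reagents that add atoms: none
Why: Chemoselective oxidation of a primary allylic alcohol on a neutral heterogeneous oxidant; the E geometry is kept and no stereocentre is α to the new carbonyl.

Step 17
Reactants: 22 β-cyclocitral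
Product: 23 β-cyclogeraniol, (2,6,6-trimethylcyclohex-1-en-1-yl)methanol
Conditions: NaBH4, MeOH, 0 °C
Reagents that add atoms: none
Why: 1,2-Reduction of a hindered conjugated aldehyde to the allylic alcohol.

Step 18
Reactants: 23 β-cyclogeraniol
Product: 24 [(1R,6R)-2,2,6-trimethyl-7-oxabicyclo[4.1.0]heptan-1-yl]methanol
Conditions: Ti(Oi-Pr)4 (0.2 equiv), D-(−)-diethyl tartrate (0.24 equiv), t-BuOOH, 4 Å molecular sieves, CH2Cl2, −20 °C
Reagents that add atoms: tert-butyl hydroperoxide, CC(C)(C)OO
Why: Sharpless asymmetric epoxidation of a tetrasubstituted allylic alcohol. The D-(−)-tartrate should deliver oxygen to the face that makes the methyl-bearing carbon (later C5') R, by reagent control alone.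

Step 19
Reactants: 24 [(1R,6R)-2,2,6-trimethyl-7-oxabicyclo[4.1.0]heptan-1-yl]methanol
Product: 25 (1S,6R)-2,2,6-trimethyl-7-oxabicyclo[4.1.0]heptane-1-carbaldehyde
Conditions: Dess–Martin periodinane, NaHCO3, CH2Cl2, rt
Reagents that add atoms: none
Why: Mild oxidation of the primary alcohol. The aldehyde has no α-hydrogen and the buffer spares the tetrasubstituted epoxide; the descriptor at C1 changes only through the priority rules.

Step 20
Reactants: 25 (1S,6R)-2,2,6-trimethyl-7-oxabicyclo[4.1.0]heptane-1-carbaldehyde
Product: 26 (1R)-1,3,3-trimethyl-2-methylidenecyclohexan-1-ol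
Conditions: N2H4·H2O, AcOH (cat.), MeOH, 0 °C → rt
Reagents that add atoms: none
Why: Wharton transposition: the hydrazone opens the epoxide, the vinyl diazene loses N2, and the exocyclic methylene with the tertiary carbinol results. The C–O bond at the carbinol carbon is never broken, so its configuration is kept.

Step 21
Reactants: 26 (1R)-1,3,3-trimethyl-2-methylidenecyclohexan-1-ol
Product: 28 (2R)-2-hydroxy-2,6,6-trimethylcyclohexan-1-one, via ozonide 27 (not isolated)
Conditions: O3, CH2Cl2, −78 °C; then Me2S, −78 °C → rt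
Reagents that add atoms: ozone, [O-][O+]=O
Why: Ozonolysis of the 1,1-disubstituted alkene with reductive work-up gives the α-hydroxy ketone without touching the carbinol centre.

Step 22
Reactants: 28 (2R)-2-hydroxy-2,6,6-trimethylcyclohexan-1-one; 13 diethylphosphonoacetic acid
Product: 29 (1R)-1,3,3-trimethyl-2-oxocyclohexyl (diethoxyphosphoryl)acetate
Conditions: N,N'-dicyclohexylcarbodiimide, 4-(dimethylamino)pyridine (cat.), CH2Cl2, 0 °C → rt
Reagents that add atoms: none
Why: Steglich esterification of the tertiary α-ketol, as in step 9.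

Step 23
Reactants: 29 (1R)-1,3,3-trimethyl-2-oxocyclohexyl (diethoxyphosphoryl)acetate
Product: 30 (7aR)-4,4,7a-trimethyl-5,6,7,7a-tetrahydro-1-benzofuran-2(4H)-one
Conditions: NaH, THF, 0 °C → rt
Reagents that add atoms: none
Why: Intramolecular Horner–Wadsworth–Emmons reaction, as in step 10; the butenolide fixes the Z C6'=C7' bond.

Step 24
Reactants: 30 (7aR)-4,4,7a-trimethyl-5,6,7,7a-tetrahydro-1-benzofuran-2(4H)-one
Product: 31 (7aR)-4,4,7a-trimethyl-2,4,5,6,7,7a-hexahydro-1-benzofuran-2-ol (both anomers)
Conditions: i-Bu2AlH (1.1 equiv), CH2Cl2, −78 °C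
Reagents that add atoms: none
Why: Partial reduction of the lactone to the lactol, as in step 11.

Step 25
Reactants: 31 (7aR)-4,4,7a-trimethyl-2,4,5,6,7,7a-hexahydro-1-benzofuran-2-ol; 5 2-oxo-3-(triphenyl-λ5-phosphanylidene)butyl pivalate
Product: 32 (3E,5Z)-5-[(2R)-2-hydroxy-2,6,6-trimethylcyclohexylidene]-3-methyl-2-oxopent-3-en-1-yl pivalate
Conditions: toluene, 80 °C
Reagents that add atoms: none
Why: Wittig olefination of the lactol with the stabilized ylide, as in step 12, gives the E C8'=C9' bond.

Step 26
Reactants: 32 (3E,5Z)-5-[(2R)-2-hydroxy-2,6,6-trimethylcyclohexylidene]-3-methyl-2-oxopent-3-en-1-yl pivalate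
Product: 33 (2S,3E,5Z)-2-hydroxy-5-[(2R)-2-hydroxy-2,6,6-trimethylcyclohexylidene]-3-methylpent-3-en-1-yl pivalate
Conditions: (S)-Me-CBS (0.2 equiv), BH3·SMe2, THF, −30 °C
Reagents that add atoms: none
Why: Corey–Bakshi–Shibata reduction with the same catalyst as in step 13 gives the (10'S)-carbinol, again independent of the ring centre.

Step 27
Reactants: 33 (2S,3E,5Z)-2-hydroxy-5-[(2R)-2-hydroxy-2,6,6-trimethylcyclohexylidene]-3-methylpent-3-en-1-yl pivalate
Product: 34 (2E)-3-[(2S,7aR)-4,4,7a-trimethyl-2,4,5,6,7,7a-hexahydro-1-benzofuran-2-yl]but-2-en-1-yl pivalate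
Conditions: PdCl2(MeCN)2 (5 mol%), THF, 0 °C; quench with Et3N
Reagents that add atoms: none
Why: The same syn-SN2' dehydrative cyclization as in step 14 (5-exo-trig). The (10'S)-carbinol again gives (8'S), which with the (5'R) ring places the chain cis to the C5' methyl, and C9'=C10' forms E.

Step 28
Reactants: 34 (2E)-3-[(2S,7aR)-4,4,7a-trimethyl-2,4,5,6,7,7a-hexahydro-1-benzofuran-2-yl]but-2-en-1-yl pivalate
Product: 35 (2E)-3-[(2S,7aR)-4,4,7a-trimethyl-2,4,5,6,7,7a-hexahydro-1-benzofuran-2-yl]but-2-en-1-ol
Conditions: i-Bu2AlH (2.5 equiv), CH2Cl2, −78 °C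
Reagents that add atoms: none
Why: Reductive cleavage of the pivalate, as in step 15.

Step 29
Reactants: 35 (2E)-3-[(2S,7aR)-4,4,7a-trimethyl-2,4,5,6,7,7a-hexahydro-1-benzofuran-2-yl]but-2-en-1-ol
Product: 36 (2E)-3-[(2S,7aR)-4,4,7a-trimethyl-2,4,5,6,7,7a-hexahydro-1-benzofuran-2-yl]but-2-enal
Conditions: MnO2, CH2Cl2, rt
Reagents that add atoms: none
Why: Allylic oxidation on a neutral oxidant, as in step 16.

Step 30
Reactants: 37 (2E,4E,6E)-2,7-dimethylocta-2,4,6-trienedial
Product: 38 (2E,4E,6E)-2,7-dimethylocta-2,4,6-triene-1,8-diol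
Conditions: NaBH4, MeOH/THF, 0 °C
Reagents that add atoms: none
Why: 1,2-Reduction of both conjugated aldehydes; the triene geometry is not touched.

Step 31
Reactants: 38 (2E,4E,6E)-2,7-dimethylocta-2,4,6-triene-1,8-diol
Product: 39 (2E,4E,6E)-1,8-dibromo-2,7-dimethylocta-2,4,6-triene
Conditions: PBr3, pyridine (cat.), Et2O, −10 °C
Reagents that add atoms: phosphorus tribromide, BrP(Br)Br
Why: Conversion of primary allylic alcohols to bromides; the primary bromide with the trisubstituted alkene is the stable allylic isomer.

Step 32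
Reactants: 39 (2E,4E,6E)-1,8-dibromo-2,7-dimethylocta-2,4,6-triene
Product: 40 tetraethyl [(2E,4E,6E)-2,7-dimethylocta-2,4,6-triene-1,8-diyl]bis(phosphonate)
Conditions: P(OEt)3 (neat), 90 °C
Reagents that add atoms: triethyl phosphite, CCOP(OCC)OCC
Why: Michaelis–Arbuzov reaction of a reactive bis-allylic bromide; volatile bromoethane is removed as it forms.

Step 33
Reactants: 21 (2E)-3-[(2S,6R,7aS)-6-[(tert-butyldimethylsilyl)oxy]-4,4,7a-trimethyl-2,4,5,6,7,7a-hexahydro-1-benzofuran-2-yl]but-2-enal; 40 tetraethyl [(2E,4E,6E)-2,7-dimethylocta-2,4,6-triene-1,8-diyl]bis(phosphonate)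
Product: 41 diethyl [(2E,4E,6E,8E,10E)-11-[(2S,6R,7aS)-6-[(tert-butyldimethylsilyl)oxy]-4,4,7a-trimethyl-2,4,5,6,7,7a-hexahydro-1-benzofuran-2-yl]-2,7-dimethyldodeca-2,4,6,8,10-pentaen-1-yl]phosphonate
Conditions: 40 (3 equiv), NaN(SiMe3)2 (1.0 equiv), THF, −78 °C; then 21 added slowly, −78 → 0 °C
Reagents that add atoms: none
Why: Horner–Wadsworth–Emmons reaction of an allylic phosphonate anion, E-selective at the new C11=C12 bond. The threefold excess of the linchpin and slow addition of the aldehyde favour mono-olefination, and the carbanion sits on a fragment that carries no ring ether.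

Step 34
Reactants: 41 diethyl [(2E,4E,6E,8E,10E)-11-[(2S,6R,7aS)-6-[(tert-butyldimethylsilyl)oxy]-4,4,7a-trimethyl-2,4,5,6,7,7a-hexahydro-1-benzofuran-2-yl]-2,7-dimethyldodeca-2,4,6,8,10-pentaen-1-yl]phosphonate; 36 (2E)-3-[(2S,7aR)-4,4,7a-trimethyl-2,4,5,6,7,7a-hexahydro-1-benzofuran-2-yl]but-2-enal
Product: 42 (3R,5S,8S,5'R,8'S)-3-[(tert-butyldimethylsilyl)oxy]-5,8:5',8'-diepoxy-5,8,5',8'-tetrahydro-β,β-carotene
Conditions: NaN(SiMe3)2 (1.05 equiv), THF, −78 °C; then 36, −78 → 0 °C
Reagents that add atoms: none
Why: Second Horner–Wadsworth–Emmons reaction, E-selective at C11'=C12'. The anion of 41 is spread over five double bonds and is far less basic than a tertiary alkoxide, so loss of the remote ring oxygen is uphill, and addition to the aldehyde at low temperature should outrun removal of H-8'.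

Step 35
Reactants: 42 (3R,5S,8S,5'R,8'S)-3-[(tert-butyldimethylsilyl)oxy]-5,8:5',8'-diepoxy-5,8,5',8'-tetrahydro-β,β-carotene
Product: 43 (3R,5S,8S,5'R,8'S)-5,8:5',8'-diepoxy-5,8,5',8'-tetrahydro-β,β-caroten-3-ol
Conditions: Bu4NF, THF, 0 °C → rt
Reagents that add atoms: none
Why: Fluoride cleavage of the secondary silyl ether under non-acidic conditions, which the doubly allylic C8–O bonds and the polyene tolerate.

## Compound list

1 | 1-hydroxybutan-2-one | CCC(=O)CO | starting material
2 | 2-oxobutyl pivalate | CCC(=O)COC(=O)C(C)(C)C | intermediate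
3 | (±)-3-bromo-2-oxobutyl pivalate | CC(Br)C(=O)COC(=O)C(C)(C)C | intermediate
4 | (±)-[3-oxo-4-(pivaloyloxy)butan-2-yl]triphenylphosphonium bromide | CC(C(=O)COC(=O)C(C)(C)C)[P+](c1ccccc1)(c1ccccc1)c1ccccc1.[Br-] | intermediate (not isolated)
5 | 2-oxo-3-(triphenyl-λ5-phosphanylidene)butyl pivalate | CC(C(=O)COC(=O)C(C)(C)C)=P(c1ccccc1)(c1ccccc1)c1ccccc1 | intermediate
6 | ketoisophorone (2,6,6-trimethylcyclohex-2-ene-1,4-dione) | CC1=CC(=O)CC(C)(C)C1=O | starting material
7 | (R)-4-hydroxy-2,6,6-trimethylcyclohex-2-en-1-one | CC1=C[C@H](O)CC(C)(C)C1=O | intermediate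
8 | (R)-4-[(tert-butyldimethylsilyl)oxy]-2,6,6-trimethylcyclohex-2-en-1-one | CC1=C[C@H](O[Si](C)(C)C(C)(C)C)CC(C)(C)C1=O | intermediate
9 | (4S)-4-[(tert-butyldimethylsilyl)oxy]-2,2,6-trimethylcyclohexan-1-one (C6 epimers) | CC1C[C@H](O[Si](C)(C)C(C)(C)C)CC(C)(C)C1=O | intermediate
10 | tert-butyldimethyl{[(1S)-3,5,5-trimethyl-4-(trimethylsilyloxy)cyclohex-3-en-1-yl]oxy}silane | CC1=C(O[Si](C)(C)C)C(C)(C)C[C@@H](O[Si](C)(C)C(C)(C)C)C1 | intermediate
11 | (2S,4R)-4-[(tert-butyldimethylsilyl)oxy]-2,6,6-trimethyl-2-(trimethylsilyloxy)cyclohexan-1-one | O=C1C(C)(C)C[C@@H](O[Si](C)(C)C(C)(C)C)C[C@]1(C)O[Si](C)(C)C | intermediate (not isolated)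
12 | (2S,4R)-4-[(tert-butyldimethylsilyl)oxy]-2-hydroxy-2,6,6-trimethylcyclohexan-1-one | O=C1C(C)(C)C[C@@H](O[Si](C)(C)C(C)(C)C)C[C@]1(C)O | intermediate
13 | diethylphosphonoacetic acid | CCOP(=O)(OCC)CC(=O)O | starting material
14 | (1S,5R)-5-[(tert-butyldimethylsilyl)oxy]-1,3,3-trimethyl-2-oxocyclohexyl (diethoxyphosphoryl)acetate | O=C1C(C)(C)C[C@@H](O[Si](C)(C)C(C)(C)C)C[C@]1(C)OC(=O)CP(=O)(OCC)OCC | intermediate
15 | (6R,7aS)-6-[(tert-butyldimethylsilyl)oxy]-4,4,7a-trimethyl-5,6,7,7a-tetrahydro-1-benzofuran-2(4H)-one | O=C1C=C2C(C)(C)C[C@@H](O[Si](C)(C)C(C)(C)C)C[C@]2(C)O1 | intermediate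
16 | (6R,7aS)-6-[(tert-butyldimethylsilyl)oxy]-4,4,7a-trimethyl-2,4,5,6,7,7a-hexahydro-1-benzofuran-2-ol (anomers) | OC1C=C2C(C)(C)C[C@@H](O[Si](C)(C)C(C)(C)C)C[C@]2(C)O1 | intermediate
17 | (3E,5Z)-5-[(2S,4R)-4-[(tert-butyldimethylsilyl)oxy]-2-hydroxy-2,6,6-trimethylcyclohexylidene]-3-methyl-2-oxopent-3-en-1-yl pivalate | CC(C)(C)C(=O)OCC(=O)/C(C)=C/C=C1/C(C)(C)C[C@@H](O[Si](C)(C)C(C)(C)C)C[C@]1(C)O | intermediate
18 | (2S,3E,5Z)-5-[(2S,4R)-4-[(tert-butyldimethylsilyl)oxy]-2-hydroxy-2,6,6-trimethylcyclohexylidene]-2-hydroxy-3-methylpent-3-en-1-yl pivalate (end B dienyl diol) | CC(C)(C)C(=O)OC[C@@H](O)/C(C)=C/C=C1/C(C)(C)C[C@@H](O[Si](C)(C)C(C)(C)C)C[C@]1(C)O | intermediate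
19 | (2E)-3-[(2S,6R,7aS)-6-[(tert-butyldimethylsilyl)oxy]-4,4,7a-trimethyl-2,4,5,6,7,7a-hexahydro-1-benzofuran-2-yl]but-2-en-1-yl pivalate (end B C15 pivalate) | CC(C)(C)C(=O)OC/C=C(\C)[C@@H]1C=C2C(C)(C)C[C@@H](O[Si](C)(C)C(C)(C)C)C[C@]2(C)O1 | intermediate
20 | (2E)-3-[(2S,6R,7aS)-6-[(tert-butyldimethylsilyl)oxy]-4,4,7a-trimethyl-2,4,5,6,7,7a-hexahydro-1-benzofuran-2-yl]but-2-en-1-ol | OC/C=C(\C)[C@@H]1C=C2C(C)(C)C[C@@H](O[Si](C)(C)C(C)(C)C)C[C@]2(C)O1 | intermediate
21 | (2E)-3-[(2S,6R,7aS)-6-[(tert-butyldimethylsilyl)oxy]-4,4,7a-trimethyl-2,4,5,6,7,7a-hexahydro-1-benzofuran-2-yl]but-2-enal (end B C15 aldehyde) | O=C/C=C(\C)[C@@H]1C=C2C(C)(C)C[C@@H](O[Si](C)(C)C(C)(C)C)C[C@]2(C)O1 | intermediate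
22 | β-cyclocitral (2,6,6-trimethylcyclohex-1-ene-1-carbaldehyde) | CC1=C(C=O)C(C)(C)CCC1 | starting material
23 | β-cyclogeraniol, (2,6,6-trimethylcyclohex-1-en-1-yl)methanol | CC1=C(CO)C(C)(C)CCC1 | intermediate
24 | [(1R,6R)-2,2,6-trimethyl-7-oxabicyclo[4.1.0]heptan-1-yl]methanol | CC1(C)CCC[C@@]2(C)O[C@@]12CO | intermediate
25 | (1S,6R)-2,2,6-trimethyl-7-oxabicyclo[4.1.0]heptane-1-carbaldehyde | CC1(C)CCC[C@@]2(C)O[C@@]12C=O | intermediate
26 | (1R)-1,3,3-trimethyl-2-methylidenecyclohexan-1-ol | C=C1C(C)(C)CCC[C@@]1(C)O | intermediate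
27 | (6R)-6,10,10-trimethyl-1,2,4-trioxaspiro[4.5]decan-6-ol (ozonide, spiro centre undefined) | C[C@@]1(O)CCCC(C)(C)C12OCOO2 | intermediate (not isolated)
28 | (2R)-2-hydroxy-2,6,6-trimethylcyclohexan-1-one | O=C1C(C)(C)CCC[C@@]1(C)O | intermediate
29 | (1R)-1,3,3-trimethyl-2-oxocyclohexyl (diethoxyphosphoryl)acetate | O=C1C(C)(C)CCC[C@@]1(C)OC(=O)CP(=O)(OCC)OCC | intermediate
30 | (7aR)-4,4,7a-trimethyl-5,6,7,7a-tetrahydro-1-benzofuran-2(4H)-one | O=C1C=C2C(C)(C)CCC[C@@]2(C)O1 | intermediate
31 | (7aR)-4,4,7a-trimethyl-2,4,5,6,7,7a-hexahydro-1-benzofuran-2-ol (anomers) | OC1C=C2C(C)(C)CCC[C@@]2(C)O1 | intermediate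
32 | (3E,5Z)-5-[(2R)-2-hydroxy-2,6,6-trimethylcyclohexylidene]-3-methyl-2-oxopent-3-en-1-yl pivalate | CC(C)(C)C(=O)OCC(=O)/C(C)=C/C=C1/C(C)(C)CCC[C@@]1(C)O | intermediate
33 | (2S,3E,5Z)-2-hydroxy-5-[(2R)-2-hydroxy-2,6,6-trimethylcyclohexylidene]-3-methylpent-3-en-1-yl pivalate | CC(C)(C)C(=O)OC[C@@H](O)/C(C)=C/C=C1/C(C)(C)CCC[C@@]1(C)O | intermediate
34 | (2E)-3-[(2S,7aR)-4,4,7a-trimethyl-2,4,5,6,7,7a-hexahydro-1-benzofuran-2-yl]but-2-en-1-yl pivalate | CC(C)(C)C(=O)OC/C=C(\C)[C@@H]1C=C2C(C)(C)CCC[C@@]2(C)O1 | intermediate
35 | (2E)-3-[(2S,7aR)-4,4,7a-trimethyl-2,4,5,6,7,7a-hexahydro-1-benzofuran-2-yl]but-2-en-1-ol | OC/C=C(\C)[C@@H]1C=C2C(C)(C)CCC[C@@]2(C)O1 | intermediate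
36 | (2E)-3-[(2S,7aR)-4,4,7a-trimethyl-2,4,5,6,7,7a-hexahydro-1-benzofuran-2-yl]but-2-enal (end A C15 aldehyde) | O=C/C=C(\C)[C@@H]1C=C2C(C)(C)CCC[C@@]2(C)O1 | intermediate
37 | (2E,4E,6E)-2,7-dimethylocta-2,4,6-trienedial | O=C/C(C)=C/C=C/C=C(\C)C=O | starting material
38 | (2E,4E,6E)-2,7-dimethylocta-2,4,6-triene-1,8-diol | OC/C(C)=C/C=C/C=C(\C)CO | intermediate
39 | (2E,4E,6E)-1,8-dibromo-2,7-dimethylocta-2,4,6-triene | BrC/C(C)=C/C=C/C=C(\C)CBr | intermediate
40 | tetraethyl [(2E,4E,6E)-2,7-dimethylocta-2,4,6-triene-1,8-diyl]bis(phosphonate) | CCOP(=O)(OCC)C/C(C)=C/C=C/C=C(\C)CP(=O)(OCC)OCC | intermediate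
41 | diethyl [(2E,4E,6E,8E,10E)-11-[(2S,6R,7aS)-6-[(tert-butyldimethylsilyl)oxy]-4,4,7a-trimethyl-2,4,5,6,7,7a-hexahydro-1-benzofuran-2-yl]-2,7-dimethyldodeca-2,4,6,8,10-pentaen-1-yl]phosphonate (C25 phosphonate) | CCOP(=O)(OCC)C/C(C)=C/C=C/C=C(C)/C=C/C=C(\C)[C@@H]1C=C2C(C)(C)C[C@@H](O[Si](C)(C)C(C)(C)C)C[C@]2(C)O1 | intermediate
42 | (3R,5S,8S,5'R,8'S)-3-[(tert-butyldimethylsilyl)oxy]-5,8:5',8'-diepoxy-5,8,5',8'-tetrahydro-β,β-carotene | CC(/C=C/C=C(\C)[C@@H]1C=C2C(C)(C)CCC[C@@]2(C)O1)=C\C=C\C=C(C)\C=C\C=C(/C)[C@@H]1C=C2C(C)(C)C[C@@H](O[Si](C)(C)C(C)(C)C)C[C@]2(C)O1 | intermediate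
43 | (3R,5S,8S,5'R,8'S)-5,8:5',8'-diepoxy-5,8,5',8'-tetrahydro-β,β-caroten-3-ol | CC(/C=C/C=C(\C)[C@@H]1C=C2C(C)(C)CCC[C@@]2(C)O1)=C\C=C\C=C(C)\C=C\C=C(/C)[C@@H]1C=C2C(C)(C)C[C@@H](O)C[C@]2(C)O1 | target

## Step count and least certain steps

Total: 35 steps. Longest linear sequence: 16 steps (6 to 43 through steps 4–16 and 33–35). The end A branch is 15 steps, the ylide branch 3 and the linchpin branch 3 before they join.

**Step 14 (key step; step 27 is the same reaction on 33).** Ionization may compete with the concerted displacement. It could occur at the allylic C10 carbinol, at the tertiary allylic C5 carbinol or, after closure, at the doubly allylic C8–O bond, promoted by the Lewis-acidic metal chloride or by traces of HCl. That would erode the transfer from C10 to C8 and equilibrate C8. The hindered tertiary hydroxyl may also add slowly, giving time for β-hydride loss toward a C10 ketone.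

The fallback replaces the divalent-palladium displacement by an allylic etherification through a π-allyl complex of zerovalent palladium. It sets out from 18. Methyl chloroformate and pyridine in CH2Cl2 at −20 °C should acylate only the secondary hydroxyl and give the C10 methyl carbonate of 18 F1. Pd(PPh3)4 in THF at rt then ionizes the carbonate with inversion. The tertiary alkoxide freed by decarboxylation attacks C8 of the π-allyl unit with a second inversion, so the net course is again syn and the sequence returns to 19.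

**Step 8.** The facial selectivity of the enol ether epoxidation may be poor or reversed. The silyloxy group is only homoallylic to the reacting carbon, and the pseudo-axial methyl of the gem-dimethyl group shields the face that the argument in step 8 prefers.

The fallback sets out from 8 and uses the allylic relationship, which is more reliable. H2O2 and NaOH in MeOH at 0 °C should epoxidize the enone on the face opposite to the adjacent silyloxy group and give the trans-epoxy ketone F2. MgBr2·OEt2 in Et2O at 0 °C opens the epoxide at the secondary β-carbon, since the α-carbon is quaternary and next to the carbonyl, to give the bromohydrin F3. Bu3SnH with azobisisobutyronitrile in toluene at 80 °C removes the bromine by a radical chain and returns to 12.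

**Step 12 (and step 25).** Three things may go wrong: the α-branched stabilized ylide may react slowly with the small equilibrium amount of open hydroxy enal, the Z enal may isomerize on prolonged heating, and the tertiary hydroxyl may add to the new dienone (conjugate addition), which would close the ring without control at C8.

The fallback masks the tertiary hydroxyl before the olefination and sets out from 15:
- i-Bu2AlH (3 equiv) in CH2Cl2 from −78 to 0 °C gives the (Z)-enediol F4.
- Et3SiOTf and 2,6-lutidine at −78 °C give the bis(triethylsilyl) ether F5.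
- Swern oxidation ((COCl)2, DMSO, then Et3N) converts only the primary silyl ether to the (Z)-enal F6.
- Wittig reaction with 5 in toluene at 80 °C gives the silyl-protected dienone F7.
- (S)-Me-CBS with BH3·SMe2 gives the silyl-protected carbinol F8.
- HF·pyridine buffered with pyridine in THF at 0 °C frees the tertiary hydroxyl and returns to 18.

**Step 33.** Over-olefination may occur. The C25 phosphonate 41 is more acidic than 40, so proton transfer can hand the carbanion to the product, which then reacts with a second molecule of 21.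

The fallback gives up the stepwise order. It sets out from 40, which is converted to its dianion (NaN(SiMe3)2, 2.1 equiv, THF, −78 °C) and treated with an equimolar mixture of 21 and 36. The statistical mixture contains 42 together with the symmetrical bis(end B) disilyl ether F9 and the symmetrical bis(end A) hydrocarbon-ether F10. These carry two, one and no silyloxy groups and should separate by chromatography, and the route is rejoined at 42.

## Further compounds

F1 | step 14 | (2S,3E,5Z)-5-[(2S,4R)-4-[(tert-butyldimethylsilyl)oxy]-2-hydroxy-2,6,6-trimethylcyclohexylidene]-2-[(methoxycarbonyl)oxy]-3-methylpent-3-en-1-yl pivalate | CC(C)(C)C(=O)OC[C@@H](OC(=O)OC)/C(C)=C/C=C1/C(C)(C)C[C@@H](O[Si](C)(C)C(C)(C)C)C[C@]1(C)O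
F2 | step 8 | (1S,5R,6S)-5-[(tert-butyldimethylsilyl)oxy]-1,3,3-trimethyl-7-oxabicyclo[4.1.0]heptan-2-one (epoxide oxygen trans to the silyloxy group) | O=C1C(C)(C)C[C@@H](O[Si](C)(C)C(C)(C)C)[C@@H]2O[C@]12C
F3 | step 8 | (2R,3R,4R)-3-bromo-4-[(tert-butyldimethylsilyl)oxy]-2-hydroxy-2,6,6-trimethylcyclohexan-1-one | O=C1C(C)(C)C[C@@H](O[Si](C)(C)C(C)(C)C)[C@@H](Br)[C@]1(C)O
F4 | step 12 | (2Z)-2-[(2S,4R)-4-[(tert-butyldimethylsilyl)oxy]-2-hydroxy-2,6,6-trimethylcyclohexylidene]ethan-1-ol | OC/C=C1/C(C)(C)C[C@@H](O[Si](C)(C)C(C)(C)C)C[C@]1(C)O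
F5 | step 12 | bis(triethylsilyl) ether of F4 | CC[Si](CC)(CC)OC/C=C1/C(C)(C)C[C@@H](O[Si](C)(C)C(C)(C)C)C[C@]1(C)O[Si](CC)(CC)CC
F6 | step 12 | (2Z)-2-[(2S,4R)-4-[(tert-butyldimethylsilyl)oxy]-2,6,6-trimethyl-2-(triethylsilyloxy)cyclohexylidene]acetaldehyde | O=C/C=C1/C(C)(C)C[C@@H](O[Si](C)(C)C(C)(C)C)C[C@]1(C)O[Si](CC)(CC)CC
F7 | step 12 | triethylsilyl ether of 17 at the tertiary hydroxyl | CC(C)(C)C(=O)OCC(=O)/C(C)=C/C=C1/C(C)(C)C[C@@H](O[Si](C)(C)C(C)(C)C)C[C@]1(C)O[Si](CC)(CC)CC
F8 | step 12 | triethylsilyl ether of 18 at the tertiary hydroxyl | CC(C)(C)C(=O)OC[C@@H](O)/C(C)=C/C=C1/C(C)(C)C[C@@H](O[Si](C)(C)C(C)(C)C)C[C@]1(C)O[Si](CC)(CC)CC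
F9 | step 33 | (3R,5S,8S,3'R,5'S,8'S)-3,3'-bis[(tert-butyldimethylsilyl)oxy]-5,8:5',8'-diepoxy-5,8,5',8'-tetrahydro-β,β-carotene | CC(/C=C/C=C(\C)[C@@H]1C=C2C(C)(C)C[C@@H](O[Si](C)(C)C(C)(C)C)C[C@]2(C)O1)=C\C=C\C=C(C)\C=C\C=C(/C)[C@@H]1C=C2C(C)(C)C[C@@H](O[Si](C)(C)C(C)(C)C)C[C@]2(C)O1
F10 | step 33 | (5R,8S,5'R,8'S)-5,8:5',8'-diepoxy-5,8,5',8'-tetrahydro-β,β-carotene | CC(/C=C/C=C(\C)[C@@H]1C=C2C(C)(C)CCC[C@@]2(C)O1)=C\C=C\C=C(C)\C=C\C=C(/C)[C@@H]1C=C2C(C)(C)CCC[C@@]2(C)O1
A1 | alternative 1 | (2S)-2-hydroxy-5,9-dimethyldeca-3,4,8-trien-1-yl pivalate (allene axis not defined) | CC(C)(C)C(=O)OC[C@@H](O)C=C=C(C)CCC=C(C)C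
A2 | alternative 1 | [(2S,7aR)-4,4,7a-trimethyl-2,4,5,6,7,7a-hexahydro-1-benzofuran-2-yl]methyl pivalate | CC(C)(C)C(=O)OC[C@@H]1C=C2C(C)(C)CCC[C@@]2(C)O1
A3 | alternative 2 | [(1E)-3,3-dimethoxybut-1-en-1-yl]triphenylphosphonium bromide | COC(C)(OC)/C=C/[P+](c1ccccc1)(c1ccccc1)c1ccccc1.[Br-]
A4 | alternative 2 | (2S,6R,7aS)-6-[(tert-butyldimethylsilyl)oxy]-2-(1,1-dimethoxyethyl)-4,4,7a-trimethyl-2,4,5,6,7,7a-hexahydro-1-benzofuran | COC(C)(OC)[C@@H]1C=C2C(C)(C)C[C@@H](O[Si](C)(C)C(C)(C)C)C[C@]2(C)O1
A5 | alternative 3 | (1R)-2-[(3E)-5-[(tert-butyldimethylsilyl)oxy]-3-methylpenta-1,3-dien-1-ylidene]-1,3,3-trimethylcyclohexan-1-ol (vinylallene; axis with C9' on the side of the C5' methyl when the hydroxyl is turned toward C8') | CC(C)(C)[Si](C)(C)OC/C=C(\C)C([H])=[C@@]=C1C(C)(C)CCC[C@@]1(C)O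
A6 | alternative 3 | tert-butyldimethyl{[(2E)-3-[(2S,7aR)-4,4,7a-trimethyl-2,4,5,6,7,7a-hexahydro-1-benzofuran-2-yl]but-2-en-1-yl]oxy}silane | CC(C)(C)[Si](C)(C)OC/C=C(\C)[C@@H]1C=C2C(C)(C)CCC[C@@]2(C)O1
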